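Assumption: the SMILES is taken at face value (3S,6S,7R,8R,10S, 4Z, cis-fused lactone, angelate ester); atoms carry germacrane labels (lactone O on C6, ring fusion C6/C7, angelate on C8, tertiary carbinol C10, allylic carbinol C3, lactone carbons C11–C13).

**Retrosynthetic overview**
- The last step closes both rings in one flask in the biosynthetic order: the C6–C7 bond (the farnesyl C1–C10 bond of germacrene biogenesis) is made by intramolecular addition of a 2-(methoxycarbonyl)allyl chromium to a Z-enal, then O6 lactonises onto C12. C6 and C7 are set here.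
- The acyclic bromo-enal comes from an α-angeloyloxy aldehyde (C7) by vinylalumination with methyl propiolate (C11–C13) and SN2′ bromination; the C6 enal is unmasked from a PMB ether.
- C3 and the Z C4=C5 alkene come from CBS reduction of a Z-enone, made by adding a Z-alkenyllithium (from but-2-yn-1-ol) to a γ-lactone.
- C8 and C10 come from a proline aldol of acetone with 1,3-dithiane-2-carbaldehyde (C8), then a hydroxyl-directed SmI2 ketyl–acrylate coupling (C10, with C1–C3 as the γ-lactone).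
- No ring of the target exists before step 14: carbocycle first, lactone second.

**Route**

Step 1
Reactants: 1 1,3-dithiane
Product: 3 1,3-dithiane-2-carbaldehyde, via 2-lithio-1,3-dithiane 2 (not isolated)
Conditions: n-BuLi, THF, −30 °C; DMF, −78 → 0 °C; 1 M HCl
Reagents that add atoms: N,N-dimethylformamide, CN(C)C=O
Why: Formylation of 2-lithio-1,3-dithiane (Corey–Seebach acyl-anion chemistry): n-BuLi removes the C2 proton, the anion adds once to DMF to give a hemiaminal alkoxide that cannot add a second time, and acidic work-up releases the aldehyde; no stereocenter is formed.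

Step 2
Reactants: 3 1,3-dithiane-2-carbaldehyde, 4 acetone
Product: 5 (4R)-4-(1,3-dithian-2-yl)-4-hydroxybutan-2-one
Conditions: (S)-proline (20 mol %), acetone, 4 °C
Reagents that add atoms: none
Why: Proline-catalysed direct aldol reaction (List–Barbas aldol), for which α-thioacetal aldehydes are good acceptors that do not act as donors: the (S)-proline enamine of acetone attacks the Re face of the aldehyde in the hydrogen-bonded Houk–List transition state, which sets C8 as R, the same sense as in the known (R)-adducts of isobutyraldehyde.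

Step 3
Reactants: 5 (4R)-4-(1,3-dithian-2-yl)-4-hydroxybutan-2-one, 6 methyl acrylate
Product: 8 (5S)-5-[(2R)-2-(1,3-dithian-2-yl)-2-hydroxyethyl]-5-methyloxolan-2-one, via hydroxy ester 7 (not isolated)
Conditions: SmI2 (2.5 equiv), MeOH (2 equiv), THF, −78 → 0 °C
Reagents that add atoms: none
Why: Hydroxyl-directed SmI2 ketyl–olefin coupling with in situ lactonisation: trivalent samarium bridges the ketyl oxygen and the C8 hydroxyl in a six-membered chelate, the ketyl carbon adds to the acrylate on the face anti to the equatorial dithianyl group so that O8 and O10 become 1,3-anti (C10 S), and the samarium γ-alkoxide then closes onto the ester to give the γ-lactone.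

Step 4
Reactants: 8 (5S)-5-[(2R)-2-(1,3-dithian-2-yl)-2-hydroxyethyl]-5-methyloxolan-2-one, 9 angelic acid
Product: 11 (1R)-1-(1,3-dithian-2-yl)-2-[(2S)-2-methyl-5-oxooxolan-2-yl]ethyl (2Z)-2-methylbut-2-enoate, via mixed anhydride 10 (not isolated)
Conditions: 9, 2,4,6-Cl3C6H2COCl, Et3N, toluene, rt; then 8, toluene, 80 °C (no DMAP)
Reagents that add atoms: none
Why: Yamaguchi esterification through the preformed mixed anhydride without DMAP, the standard way to acylate a hindered secondary alcohol with angelic acid without isomerisation to the tiglate; the reaction occurs at oxygen, so C8 keeps its configuration, and the lactone and dithiane are inert.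

Step 5
Reactants: 12 but-2-yn-1-ol
Product: 14 (2Z)-3-iodobut-2-en-1-ol, via alkenylalanate 13 (not isolated)
Conditions: NaAlH2(OCH2CH2OMe)2, THF, 0 °C → rt; I2, −78 → 0 °C
Reagents that add atoms: iodine, II
Why: Hydroxyl-directed trans-hydroalumination of a propargylic alcohol followed by iodinolysis: hydride goes to C2 and aluminium to C3 inside a five-membered alkoxyaluminate, so iodine replaces aluminium cis to the CH2OH group and the Z geometry of the later C4=C5 bond is fixed.

Step 6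
Reactants: 14 (2Z)-3-iodobut-2-en-1-ol
Product: 15 1-({[(2Z)-3-iodobut-2-en-1-yl]oxy}methyl)-4-methoxybenzene
Conditions: NaH, 4-MeOC6H4CH2Cl, Bu4NI (cat.), THF, 0 °C → rt
Reagents that add atoms: 4-methoxybenzyl chloride, COc1ccc(CCl)cc1
Why: Williamson ether synthesis: the sodium alkoxide is benzylated by PMBCl (iodide catalysis) while the vinyl iodide is inert to SN2 attack, and the PMB ether survives organolithium, borane and silyl triflate chemistry yet is removed oxidatively later.

Step 7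
Reactants: 11 (1R)-1-(1,3-dithian-2-yl)-2-[(2S)-2-methyl-5-oxooxolan-2-yl]ethyl (2Z)-2-methylbut-2-enoate, 15 1-({[(2Z)-3-iodobut-2-en-1-yl]oxy}methyl)-4-methoxybenzene
Product: 18 (1R,3S,7Z)-1-(1,3-dithian-2-yl)-3-hydroxy-9-[(4-methoxybenzyl)oxy]-3,7-dimethyl-6-oxonon-7-en-1-yl (2Z)-2-methylbut-2-enoate, via alkenyllithium 16 (not isolated), via lithium lactolate 17 (not isolated)
Conditions: 15 (1.2 equiv), t-BuLi (2.4 equiv), Et2O, −78 °C; then 11, THF, −78 °C; aq NH4Cl, −78 °C
Reagents that add atoms: none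
Why: Iodine–lithium exchange with retention of alkene geometry, then mono-addition of the alkenyllithium to a γ-lactone: the tetrahedral lithium lactolate is stable at −78 °C so the ketone is only released on quenching, and the γ-lactone carbonyl is attacked much faster than the hindered, conjugated angelate ester; the Z-alkene and C8/C10 are untouched.

Step 8
Reactants: 18 (1R,3S,7Z)-1-(1,3-dithian-2-yl)-3-hydroxy-9-[(4-methoxybenzyl)oxy]-3,7-dimethyl-6-oxonon-7-en-1-yl (2Z)-2-methylbut-2-enoate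
Product: 19 (1R,3S,6S,7Z)-1-(1,3-dithian-2-yl)-3,6-dihydroxy-9-[(4-methoxybenzyl)oxy]-3,7-dimethylnon-7-en-1-yl (2Z)-2-methylbut-2-enoate
Conditions: (R)-2-methyl-CBS-oxazaborolidine [(3aR)-1-methyl-3,3-diphenyltetrahydro-1H,3H-pyrrolo[1,2-c][1,3,2]oxazaborole] (0.3 equiv), BH3·SMe2, THF, −30 °C; aqueous work-up
Reagents that add atoms: none
Why: Corey–Bakshi–Shibata reduction: the ketone binds to the oxazaborolidine–borane complex with the α-branched alkenyl group as the large substituent and hydride is delivered intramolecularly to give the S carbinol at C3 under catalyst control (the (S)-catalyst gives R with alkenyl or aryl ketones, so the (R)-catalyst is used), while esters, dithiane and PMB ether are not reduced at −30 °C.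

Step 9
Reactants: 19 (1R,3S,6S,7Z)-1-(1,3-dithian-2-yl)-3,6-dihydroxy-9-[(4-methoxybenzyl)oxy]-3,7-dimethylnon-7-en-1-yl (2Z)-2-methylbut-2-enoate
Product: 20 (1R,3S,6S,7Z)-1-(1,3-dithian-2-yl)-9-[(4-methoxybenzyl)oxy]-3,7-dimethyl-3,6-bis[(triethylsilyl)oxy]non-7-en-1-yl (2Z)-2-methylbut-2-enoate
Conditions: Et3SiOTf (3 equiv), 2,6-lutidine, CH2Cl2, −78 → 0 °C
Reagents that add atoms: triethylsilyl trifluoromethanesulfonate, CC[Si](CC)(CC)OS(=O)(=O)C(F)(F)F
Why: Silylation with a silyl triflate and a hindered pyridine base, conditions that protect tertiary as well as secondary alcohols: O10 must be blocked so that the C7 aldehyde of step 10 cannot close to a five-membered lactol, and O3 so that the Z-enal of step 12 cannot close to a dihydrofuranol and aromatise to a furan.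

Step 10
Reactants: 20 (1R,3S,6S,7Z)-1-(1,3-dithian-2-yl)-9-[(4-methoxybenzyl)oxy]-3,7-dimethyl-3,6-bis[(triethylsilyl)oxy]non-7-en-1-yl (2Z)-2-methylbut-2-enoate
Product: 21 (2R,4S,7S,8Z)-10-[(4-methoxybenzyl)oxy]-4,8-dimethyl-1-oxo-4,7-bis[(triethylsilyl)oxy]dec-8-en-2-yl (2Z)-2-methylbut-2-enoate
Conditions: MeI, CaCO3, MeCN/H2O (4:1), 45 °C
Reagents that add atoms: water, O
Why: Alkylative hydrolysis of a 1,3-dithiane: double S-methylation turns the thioacetal into a leaving group that water displaces under CaCO3 buffering, a neutral and non-oxidising unmasking that leaves the PMB ether, silyl ethers, alkenes and the configuration of the α-acyloxy carbon C8 unchanged.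

Step 11
Reactants: 21 (2R,4S,7S,8Z)-10-[(4-methoxybenzyl)oxy]-4,8-dimethyl-1-oxo-4,7-bis[(triethylsilyl)oxy]dec-8-en-2-yl (2Z)-2-methylbut-2-enoate, 22 methyl propiolate
Product: 24 methyl (4R,6S,9S,10Z)-3-hydroxy-12-[(4-methoxybenzyl)oxy]-6,10-dimethyl-2-methylidene-4-{[(2Z)-2-methylbut-2-enoyl]oxy}-6,9-bis[(triethylsilyl)oxy]dodec-10-enoate (both C3 epimers), via alkenylalane 23 (not isolated)
Conditions: 22, i-Bu2AlH, NMO, THF, 0 °C; then 21, 0 °C → rt; aq Rochelle salt
Reagents that add atoms: none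
Why: Vinylalumination, an amine-free equivalent of the Morita–Baylis–Hillman reaction: i-Bu2AlH with NMO adds hydride 1,4 to methyl propiolate and the resulting α-aluminio acrylate adds only to the aldehyde, so the base-sensitive α-acyloxy aldehyde is neither epimerised nor subject to acyl migration; the new carbinol carbon C7 forms as a mixture that is erased in step 13.

Step 12
Reactants: 24 methyl (4R,6S,9S,10Z)-3-hydroxy-12-[(4-methoxybenzyl)oxy]-6,10-dimethyl-2-methylidene-4-{[(2Z)-2-methylbut-2-enoyl]oxy}-6,9-bis[(triethylsilyl)oxy]dodec-10-enoate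
Product: 26 methyl (4R,6S,9S,10Z)-3-hydroxy-6,10-dimethyl-2-methylidene-4-{[(2Z)-2-methylbut-2-enoyl]oxy}-12-oxo-6,9-bis[(triethylsilyl)oxy]dodec-10-enoate, via allylic alcohol 25 (not isolated)
Conditions: DDQ, CH2Cl2/pH 7 buffer, 0 °C; crude 25, then TEMPO (2,2,6,6-tetramethylpiperidin-1-oxyl, 10 mol %), PhI(OAc)2, CH2Cl2, rt
Reagents that add atoms: none
Why: Oxidative cleavage of the PMB ether with DDQ (benzylic hydride abstraction and hydrolysis) followed by oxoammonium (TEMPO/PhI(OAc)2) oxidation of the crude alcohol, which is selective for the primary allylic hydroxyl over the secondary Morita–Baylis–Hillman hydroxyl and converts Z-allylic alcohols into Z-enals without isomerisation.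

Step 13
Reactants: 26 methyl (4R,6S,9S,10Z)-3-hydroxy-6,10-dimethyl-2-methylidene-4-{[(2Z)-2-methylbut-2-enoyl]oxy}-12-oxo-6,9-bis[(triethylsilyl)oxy]dodec-10-enoate
Product: 27 methyl (2Z,4R,6S,9S,10Z)-2-(bromomethyl)-6,10-dimethyl-4-{[(2Z)-2-methylbut-2-enoyl]oxy}-12-oxo-6,9-bis[(triethylsilyl)oxy]dodeca-2,10-dienoate
Conditions: NBS, Me2S, CH2Cl2, −20 → 0 °C
Reagents that add atoms: N-bromosuccinimide, O=C1CCC(=O)N1Br
Why: SN2′ bromination of a Morita–Baylis–Hillman alcohol with the Corey–Kim reagent: the alkoxysulfonium group at C7 is expelled as bromide attacks the methylene carbon, giving the thermodynamically preferred (2Z)-2-(bromomethyl)enoate with C8 cis to CH2Br under neutral conditions that spare the enal and silyl ethers.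

Step 14
Reactants: 27 methyl (2Z,4R,6S,9S,10Z)-2-(bromomethyl)-6,10-dimethyl-4-{[(2Z)-2-methylbut-2-enoyl]oxy}-12-oxo-6,9-bis[(triethylsilyl)oxy]dodeca-2,10-dienoate
Product: 30 (3aR,4R,6S,9S,10Z,11aS)-6,9-dihydroxy-6,10-dimethyl-3-methylidene-2-oxo-2,3,3a,4,5,6,7,8,9,11a-decahydrocyclodeca[b]furan-4-yl (2Z)-2-methylbut-2-enoate, via seco hydroxy ester 28 (not isolated), via bis-silyl lactone 29 (not isolated)
Conditions: CrCl2 (10 equiv), THF, rt, syringe-pump addition of 27 (final 2 mM); then 2 M aq HCl, rt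
Reagents that add atoms: none
Why: Intramolecular Nozaki–Hiyama–Kishi-type 2-(alkoxycarbonyl)allylation followed by lactonisation, the chromium Barbier route to α-methylene-γ-butyrolactones run here as a macrocyclisation: the allylchromium adds through C7 to the enal in a closed chair transition state with the C8 substituent axial (Z allyl unit), which gives the syn alkoxide and hence the cis-fused lactone (C6 S, C7 R), the face being set by C8 (H8 eclipsing the allyl unit to avoid A(1,3) strain, bond formation anti to the C9 arm), and aqueous HCl then closes the lactone and cleaves both triethylsilyl ethers.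

**Compound list**
1 | 1,3-dithiane | C1CSCSC1 | starting material
2 | 2-lithio-1,3-dithiane | [Li]C1SCCCS1 | intermediate
3 | 1,3-dithiane-2-carbaldehyde | O=CC1SCCCS1 | intermediate
4 | acetone | CC(C)=O | starting material
5 | (4R)-4-(1,3-dithian-2-yl)-4-hydroxybutan-2-one | CC(=O)C[C@@H](O)C1SCCCS1 | intermediate
6 | methyl acrylate | C=CC(=O)OC | starting material
7 | methyl (4S,6R)-6-(1,3-dithian-2-yl)-4,6-dihydroxy-4-methylhexanoate | COC(=O)CC[C@](C)(O)C[C@@H](O)C1SCCCS1 | intermediate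
8 | (5S)-5-[(2R)-2-(1,3-dithian-2-yl)-2-hydroxyethyl]-5-methyloxolan-2-one | O=C1CC[C@@](C)(C[C@@H](O)C2SCCCS2)O1 | intermediate
9 | angelic acid, (2Z)-2-methylbut-2-enoic acid | C/C=C(/C)C(=O)O | starting material
10 | (2Z)-2-methylbut-2-enoic 2,4,6-trichlorobenzoic anhydride | C/C=C(/C)C(=O)OC(=O)c1c(Cl)cc(Cl)cc1Cl | intermediate
11 | (1R)-1-(1,3-dithian-2-yl)-2-[(2S)-2-methyl-5-oxooxolan-2-yl]ethyl (2Z)-2-methylbut-2-enoate | O=C1CC[C@@](C)(C[C@@H](OC(=O)/C(C)=C\C)C2SCCCS2)O1 | intermediate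
12 | but-2-yn-1-ol | CC#CCO | starting material
13 | sodium 2,2-bis(2-methoxyethoxy)-3-methyl-2,5-dihydro-1,2-oxaluminol-2-uide (cyclic Z-alkenylalanate, Al on C3 cis to the CH2O arm) | CC1=CCO[Al-]1(OCCOC)OCCOC.[Na+] | intermediate
14 | (2Z)-3-iodobut-2-en-1-ol | C/C(I)=C/CO | intermediate
15 | 1-({[(2Z)-3-iodobut-2-en-1-yl]oxy}methyl)-4-methoxybenzene | C/C(I)=C/COCc1ccc(OC)cc1 | intermediate
16 | {(2E)-4-[(4-methoxybenzyl)oxy]but-2-en-2-yl}lithium (Li cis to the CH2O arm, geometry of 15 retained) | C/C([Li])=C/COCc1ccc(OC)cc1 | intermediate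
17 | lithium (5S)-5-[(2R)-2-(1,3-dithian-2-yl)-2-{[(2Z)-2-methylbut-2-enoyl]oxy}ethyl]-2-{(2Z)-4-[(4-methoxybenzyl)oxy]but-2-en-2-yl}-5-methyloxolan-2-olate (both C2 epimers) | C/C(=C/COCc1ccc(OC)cc1)C1(O[Li])CC[C@@](C)(C[C@@H](OC(=O)/C(C)=C\C)C2SCCCS2)O1 | intermediate
18 | (1R,3S,7Z)-1-(1,3-dithian-2-yl)-3-hydroxy-9-[(4-methoxybenzyl)oxy]-3,7-dimethyl-6-oxonon-7-en-1-yl (2Z)-2-methylbut-2-enoate | C/C(=C/COCc1ccc(OC)cc1)C(=O)CC[C@](C)(O)C[C@@H](OC(=O)/C(C)=C\C)C1SCCCS1 | intermediate
19 | (1R,3S,6S,7Z)-1-(1,3-dithian-2-yl)-3,6-dihydroxy-9-[(4-methoxybenzyl)oxy]-3,7-dimethylnon-7-en-1-yl (2Z)-2-methylbut-2-enoate | C/C(=C/COCc1ccc(OC)cc1)[C@@H](O)CC[C@](C)(O)C[C@@H](OC(=O)/C(C)=C\C)C1SCCCS1 | intermediate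
20 | (1R,3S,6S,7Z)-1-(1,3-dithian-2-yl)-9-[(4-methoxybenzyl)oxy]-3,7-dimethyl-3,6-bis[(triethylsilyl)oxy]non-7-en-1-yl (2Z)-2-methylbut-2-enoate | C/C(=C/COCc1ccc(OC)cc1)[C@@H](O[Si](CC)(CC)CC)CC[C@](C)(O[Si](CC)(CC)CC)C[C@@H](OC(=O)/C(C)=C\C)C1SCCCS1 | intermediate
21 | (2R,4S,7S,8Z)-10-[(4-methoxybenzyl)oxy]-4,8-dimethyl-1-oxo-4,7-bis[(triethylsilyl)oxy]dec-8-en-2-yl (2Z)-2-methylbut-2-enoate | C/C(=C/COCc1ccc(OC)cc1)[C@@H](O[Si](CC)(CC)CC)CC[C@](C)(O[Si](CC)(CC)CC)C[C@@H](OC(=O)/C(C)=C\C)C=O | intermediate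
22 | methyl propiolate (methyl prop-2-ynoate) | C#CC(=O)OC | starting material
23 | methyl 2-[bis(2-methylpropyl)alumanyl]prop-2-enoate | C=C(C(=O)OC)[Al](CC(C)C)CC(C)C | intermediate
24 | methyl (4R,6S,9S,10Z)-3-hydroxy-12-[(4-methoxybenzyl)oxy]-6,10-dimethyl-2-methylidene-4-{[(2Z)-2-methylbut-2-enoyl]oxy}-6,9-bis[(triethylsilyl)oxy]dodec-10-enoate (both C3 epimers) | C/C(=C/COCc1ccc(OC)cc1)[C@@H](O[Si](CC)(CC)CC)CC[C@](C)(O[Si](CC)(CC)CC)C[C@@H](OC(=O)/C(C)=C\C)C(O)C(=C)C(=O)OC | intermediate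
25 | methyl (4R,6S,9S,10Z)-3,12-dihydroxy-6,10-dimethyl-2-methylidene-4-{[(2Z)-2-methylbut-2-enoyl]oxy}-6,9-bis[(triethylsilyl)oxy]dodec-10-enoate (both C3 epimers) | C/C(=C/CO)[C@@H](O[Si](CC)(CC)CC)CC[C@](C)(O[Si](CC)(CC)CC)C[C@@H](OC(=O)/C(C)=C\C)C(O)C(=C)C(=O)OC | intermediate
26 | methyl (4R,6S,9S,10Z)-3-hydroxy-6,10-dimethyl-2-methylidene-4-{[(2Z)-2-methylbut-2-enoyl]oxy}-12-oxo-6,9-bis[(triethylsilyl)oxy]dodec-10-enoate (both C3 epimers) | C/C(=C/C=O)[C@@H](O[Si](CC)(CC)CC)CC[C@](C)(O[Si](CC)(CC)CC)C[C@@H](OC(=O)/C(C)=C\C)C(O)C(=C)C(=O)OC | intermediate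
27 | methyl (2Z,4R,6S,9S,10Z)-2-(bromomethyl)-6,10-dimethyl-4-{[(2Z)-2-methylbut-2-enoyl]oxy}-12-oxo-6,9-bis[(triethylsilyl)oxy]dodeca-2,10-dienoate | C/C(=C/C=O)[C@@H](O[Si](CC)(CC)CC)CC[C@](C)(O[Si](CC)(CC)CC)C[C@@H](OC(=O)/C(C)=C\C)/C=C(\CBr)C(=O)OC | intermediate
28 | methyl 2-[(1S,2S,3Z,5S,8S,10R)-2-hydroxy-4,8-dimethyl-10-{[(2Z)-2-methylbut-2-enoyl]oxy}-5,8-bis[(triethylsilyl)oxy]cyclodec-3-en-1-yl]prop-2-enoate | C=C(C(=O)OC)[C@H]1[C@@H](O)/C=C(/C)[C@@H](O[Si](CC)(CC)CC)CC[C@](C)(O[Si](CC)(CC)CC)C[C@H]1OC(=O)/C(C)=C\C | intermediate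
29 | (3aR,4R,6S,9S,10Z,11aS)-6,10-dimethyl-3-methylidene-2-oxo-6,9-bis[(triethylsilyl)oxy]-2,3,3a,4,5,6,7,8,9,11a-decahydrocyclodeca[b]furan-4-yl (2Z)-2-methylbut-2-enoate | C=C1C(=O)O[C@H]2/C=C(/C)[C@@H](O[Si](CC)(CC)CC)CC[C@](C)(O[Si](CC)(CC)CC)C[C@@H](OC(=O)/C(C)=C\C)[C@@H]12 | intermediate
30 | (3aR,4R,6S,9S,10Z,11aS)-6,9-dihydroxy-6,10-dimethyl-3-methylidene-2-oxo-2,3,3a,4,5,6,7,8,9,11a-decahydrocyclodeca[b]furan-4-yl (2Z)-2-methylbut-2-enoate | C=C1C(=O)O[C@H]2/C=C(/C)[C@@H](O)CC[C@](C)(O)C[C@@H](OC(=O)/C(C)=C\C)[C@@H]12 | target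

**Step count**
Total: 14 steps. Longest linear sequence: 12 steps (steps 1–4 and 7–14, from 1,3-dithiane); steps 5–6 make the alkenyl iodide in parallel.

**Three steps most likely to fail**

Step 14 (macrocyclisation and lactonisation). The allylchromium carries the angelate one carbon beyond its γ-carbon and could lose it by 1,4-elimination to a diene. Ten-membered ring closure competes with oligomerisation. The facial sense relative to C8 rests on an acyclic A(1,3) model that the ring may override. The fallback keeps the same C6–C7 ring closure but uses a boron allyl, which does not eliminate and reacts only through a closed chair. It sets out from 24: acetylation (Ac2O, pyridine) gives the Morita–Baylis–Hillman acetate F1. Borylation with allylic transposition (B2pin2, Pd2(dba)3 cat., toluene, 50 °C) gives the Z-configured 2-(methoxycarbonyl)allyl pinacol boronate F2. DDQ and then TEMPO/PhI(OAc)2, as in step 12, unmask the boronate enal F3. Heating F3 at high dilution (toluene, 80 °C) effects intramolecular allylboration and lactonisation to the bis-silyl lactone 29, where the route is rejoined (2 M HCl gives 30).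

Step 3 (SmI2 coupling). The C10 configuration depends on the chelate model (chain added anti to the C8 substituent); if the ratio is poor or inverted, C10 is set by a closed-shell chelation-controlled addition instead. The fallback sets out from 5: TiCl4 (CH2Cl2, −78 °C) forms the titanium alkoxide chelate and allyltrimethylsilane adds axially (Sakurai allylation) to give the homoallylic 1,3-anti diol F4. Angeloylation of the secondary hydroxyl with mixed anhydride 10 gives the angelate F5. Hydroboration of the terminal alkene (9-BBN, then NaBO3) gives the primary alcohol F6. Dess–Martin periodinane (excess, NaHCO3) oxidises F6 through the aldehyde and the lactol to lactone 11, where the route is rejoined.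

Step 7 (alkenyllithium addition). The angelate ester may compete with the lactone for the organolithium, and the Z-enone is sensitive. The fallback reverses the order of acylation and addition. It sets out from 8: alkenyllithium 16 (2.2 equiv, the first equivalent deprotonating the hydroxyl) is added at −78 °C to give the dihydroxy enone F7. The secondary C8 hydroxyl of F7 is then acylated selectively over the tertiary one with preformed mixed anhydride 10 (amine-free, toluene, 60 °C), which returns to 18.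

Further compounds
F1 | step 14 | methyl (4R,6S,9S,10Z)-3-acetoxy-12-[(4-methoxybenzyl)oxy]-6,10-dimethyl-2-methylidene-4-{[(2Z)-2-methylbut-2-enoyl]oxy}-6,9-bis[(triethylsilyl)oxy]dodec-10-enoate | C/C(=C/COCc1ccc(OC)cc1)[C@@H](O[Si](CC)(CC)CC)CC[C@](C)(O[Si](CC)(CC)CC)C[C@@H](OC(=O)/C(C)=C\C)C(OC(C)=O)C(=C)C(=O)OC
F2 | step 14 | methyl (2E,4R,6S,9S,10Z)-12-[(4-methoxybenzyl)oxy]-6,10-dimethyl-4-{[(2Z)-2-methylbut-2-enoyl]oxy}-2-[(4,4,5,5-tetramethyl-1,3,2-dioxaborolan-2-yl)methyl]-6,9-bis[(triethylsilyl)oxy]dodeca-2,10-dienoate | C/C(=C/COCc1ccc(OC)cc1)[C@@H](O[Si](CC)(CC)CC)CC[C@](C)(O[Si](CC)(CC)CC)C[C@@H](OC(=O)/C(C)=C\C)/C=C(\CB1OC(C)(C)C(C)(C)O1)C(=O)OC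
F3 | step 14 | methyl (2E,4R,6S,9S,10Z)-6,10-dimethyl-4-{[(2Z)-2-methylbut-2-enoyl]oxy}-12-oxo-2-[(4,4,5,5-tetramethyl-1,3,2-dioxaborolan-2-yl)methyl]-6,9-bis[(triethylsilyl)oxy]dodeca-2,10-dienoate | C/C(=C/C=O)[C@@H](O[Si](CC)(CC)CC)CC[C@](C)(O[Si](CC)(CC)CC)C[C@@H](OC(=O)/C(C)=C\C)/C=C(\CB1OC(C)(C)C(C)(C)O1)C(=O)OC
F4 | step 3 | (1R,3S)-1-(1,3-dithian-2-yl)-3-methylhex-5-ene-1,3-diol | C=CC[C@](C)(O)C[C@@H](O)C1SCCCS1
F5 | step 3 | (1R,3S)-1-(1,3-dithian-2-yl)-3-hydroxy-3-methylhex-5-en-1-yl (2Z)-2-methylbut-2-enoate | C=CC[C@](C)(O)C[C@@H](OC(=O)/C(C)=C\C)C1SCCCS1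
F6 | step 3 | (1R,3S)-1-(1,3-dithian-2-yl)-3,6-dihydroxy-3-methylhexyl (2Z)-2-methylbut-2-enoate | OCCC[C@](C)(O)C[C@@H](OC(=O)/C(C)=C\C)C1SCCCS1
F7 | step 7 | (2Z,7S,9R)-9-(1,3-dithian-2-yl)-7,9-dihydroxy-1-[(4-methoxybenzyl)oxy]-3,7-dimethylnon-2-en-4-one | C/C(=C/COCc1ccc(OC)cc1)C(=O)CC[C@](C)(O)C[C@@H](O)C1SCCCS1
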